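The target is a diarylmethane: one CH2 links C5 of an aspidinol ring (ring A, carrying butanoyl, methyl and methoxy) to the only unsubstituted carbon of a methylphloroacetophenone ring (ring B). Everything rests on disconnecting the bond between this CH2 and ring B. In a biomimetic key step, the aspidinol Mannich base loses dimethylamine, with the help of the ring A hydroxyl at C6 next to the CH2-bearing carbon, to give an ortho-quinone methide, and the free ring carbon of methylphloroacetophenone, flanked by two hydroxyls, adds to its exocyclic methylene. Both halves come from 2-methylphloroglucinol, and all other ring positions are blocked.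

Key step: step 5

Remark (assumption): the target has no stereocentre and no other stereogenic element, so it is achiral and the route needs no stereocontrol.

Numbering used below: ring A has C1 butanoyl, C2 OH, C3 CH3, C4 OCH3, C5 CH2 bridge, C6 OH. Ring B, numbered as the acetophenone, has C1 acetyl, C2 OH, C3 CH3, C4 OH, C5 bridge carbon, C6 OH.

**Step 1**
Reactants: 1 2-methylphloroglucinol (2-methylbenzene-1,3,5-triol)
Product: 2 1-(2,4,6-trihydroxy-3-methylphenyl)butan-1-one
Conditions: PrCOCl (1.05 equiv), AlCl3 (3.5 equiv), CH2Cl2/PhNO2, 0 °C → rt; ice/1 M HCl
Reagents that add atoms: butanoyl chloride, CCCC(=O)Cl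
Why: Friedel–Crafts C-acylation; the two free ring positions of 1 are equivalent by symmetry, so mono-acylation can give only 2, and the chelated acyl group deactivates the ring towards a second acylation.

**Step 2**
Reactants: 2 1-(2,4,6-trihydroxy-3-methylphenyl)butan-1-one
Product: 3 aspidinol, 1-(2,6-dihydroxy-4-methoxy-3-methylphenyl)butan-1-one
Conditions: Me2SO4 (1.0 equiv), K2CO3 (1.0 equiv), acetone, rt → 40 °C
Reagents that add atoms: dimethyl sulfate, COS(=O)(=O)OC
Why: Stoichiometric Williamson-type O-methylation; the C4–OH para to the ketone is the most acidic hydroxyl and the only one neither chelated nor shielded by the butanoyl group, so it should be methylated in preference to the C2 and C6 hydroxyls, as is usual for 2,4,6-trihydroxyacylbenzenes.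

**Step 3**
Reactants: 3 aspidinol
Product: 4 1-{3-[(dimethylamino)methyl]-2,6-dihydroxy-4-methoxy-5-methylphenyl}butan-1-one (Mannich base)
Conditions: Me2N+=CH2 I− (1.1 equiv), MeCN, 0 °C → rt; sat. aq NaHCO3
Reagents that add atoms: N,N-dimethylmethyleneiminium iodide (Eschenmoser's salt), C=[N+](C)C.[I-]
Why: Mannich aminomethylation by electrophilic aromatic substitution; C5 is the only unsubstituted ring carbon of 3 and is activated by the ortho C6–OH, the para C2–OH and the ortho methoxy group, and the preformed iminium salt avoids free formaldehyde, which would bridge two molecules of 3.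

**Step 4**
Reactants: 1 2-methylphloroglucinol
Product: 5 1-(2,4,6-trihydroxy-3-methylphenyl)ethan-1-one (methylphloroacetophenone)
Conditions: AcCl (1.05 equiv), AlCl3 (3.5 equiv), CH2Cl2/PhNO2, 0 °C → rt; ice/1 M HCl
Reagents that add atoms: acetyl chloride, CC(=O)Cl
Why: Friedel–Crafts C-acylation at one of the two symmetry-equivalent free positions of 1, as in step 1.

**Step 5**
Reactants: 4 Mannich base of aspidinol; 5 methylphloroacetophenone
Product: 7 1-{3-[(3-acetyl-2,4,6-trihydroxy-5-methylphenyl)methyl]-2,6-dihydroxy-4-methoxy-5-methylphenyl}butan-1-one (target), via ortho-quinone methide 6 (not isolated)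
Conditions: 5 (2 equiv), degassed 1,4-dioxane, 100 °C, Ar sweep; slow addition of 4
Reagents that add atoms: none
Why: Thermal E1cB-type loss of dimethylamine from the ammonium phenolate form of 4, assisted by the C6–OH ortho (and the C2–OH para) to the aminomethyl-bearing C5, should unmask the electron-poor ortho-quinone methide 6. Phenol 5 then adds in a conjugate (Michael-type) fashion through its only unsubstituted ring carbon C5, which lies between the C4 and C6 hydroxyls, to the exocyclic CH2 of 6, and rearomatisation of ring A followed by tautomerisation of ring B completes the diarylmethane. The closest known reaction type is the Mannich-base/ortho-quinone methide C-alkylation of phenols and acylphloroglucinols used for methylene-bridged phloroglucinol dimers, which mirrors the presumed biosynthetic bridging. No ring is closed and no stereocentre is created. The step needs cross-coupling over homo-coupling and C- over O-alkylation: 4 has no free ring carbon, so 6 cannot be captured by its own precursor, 5 offers a single nucleophilic carbon, any O-adduct can revert to 6 whereas the C-adduct is the thermodynamic sink, and slow addition of 4 to excess 5 under neutral conditions with removal of Me2NH should limit self-reaction of 6 and base-mediated exchange of the bridge.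

**Compound list**
1 | 2-methylphloroglucinol (2-methylbenzene-1,3,5-triol) | Cc1c(O)cc(O)cc1O | starting material
2 | 1-(2,4,6-trihydroxy-3-methylphenyl)butan-1-one | CCCC(=O)c1c(O)c(C)c(O)cc1O | intermediate
3 | aspidinol, 1-(2,6-dihydroxy-4-methoxy-3-methylphenyl)butan-1-one | CCCC(=O)c1c(O)c(C)c(OC)cc1O | intermediate
4 | 1-{3-[(dimethylamino)methyl]-2,6-dihydroxy-4-methoxy-5-methylphenyl}butan-1-one | CCCC(=O)c1c(O)c(C)c(OC)c(CN(C)C)c1O | intermediate
5 | 1-(2,4,6-trihydroxy-3-methylphenyl)ethan-1-one | CC(=O)c1c(O)c(C)c(O)cc1O | intermediate
6 | 2-butanoyl-3-hydroxy-5-methoxy-4-methyl-6-methylidenecyclohexa-2,4-dien-1-one (ortho-quinone methide) | CCCC(=O)C1=C(O)C(C)=C(OC)C(=C)C1=O | intermediate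
7 | 1-{3-[(3-acetyl-2,4,6-trihydroxy-5-methylphenyl)methyl]-2,6-dihydroxy-4-methoxy-5-methylphenyl}butan-1-one | CCCC(=O)c1c(O)c(C)c(OC)c(Cc2c(O)c(C)c(O)c(C(C)=O)c2O)c1O | target

Total step count: 5
Longest linear sequence: 4 steps (steps 1, 2, 3 and 5)

**Steps most likely to fail**

Step 5. The acetyl-deactivated nucleophile 5 may capture the quinone methide too slowly, so that self-reaction of the quinone methide and amine-mediated exchange of the methylene bridge between the rings (leading to symmetrical dimers) take over. The fallback sets out from 4 and comes back at 7. Compound 4 would be heated with an excess of the more nucleophilic, non-acylated 1 (4 equiv, dioxane, 60 °C), whose two free positions are equivalent, to give 1-{2,6-dihydroxy-4-methoxy-3-methyl-5-[(2,4,6-trihydroxy-3-methylphenyl)methyl]phenyl}butan-1-one F1. The acetyl group would then be introduced last, by Friedel–Crafts acetylation of the single remaining ring CH of F1 (Ac2O, BF3·OEt2, rt; aqueous NaOAc work-up), which should give 7 under non-basic conditions.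

Step 2. Site-selectivity between the three hydroxyls may be lost, with over-methylation and some C-methylation at the free ring carbon. The fallback sets out from 2 and comes back at 3. Compound 2 would be exhaustively O-methylated (excess Me2SO4, K2CO3, acetone, reflux) to 1-(2,4,6-trimethoxy-3-methylphenyl)butan-1-one F2. The two ethers ortho to the ketone would then be cleaved by carbonyl-assisted demethylation (AlCl3, PhCl, 60–80 °C, stopped at the bis-phenol); the C4 methoxy group lacks this assistance and should remain, giving 3.

Step 3. Amine may be lost prematurely from the freshly formed Mannich base while unreacted 3 is still present, which would bridge two molecules of 3; material may also be lost on isolation of the zwitterionic product. The fallback sets out from 3 and comes back at 4. Vilsmeier–Haack formylation of 3 (POCl3, DMF, MeCN, 0 °C → rt; aqueous hydrolysis) at its only free ring carbon would give 3-butanoyl-2,4-dihydroxy-6-methoxy-5-methylbenzaldehyde F3, which cannot form a quinone methide. Reductive amination of F3 (Me2NH in THF, NaBH(OAc)3, cat. AcOH, DCE, rt), carried out after all of 3 has been consumed, would then give 4.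

**Further compounds**
F1 | step 5 | 1-{2,6-dihydroxy-4-methoxy-3-methyl-5-[(2,4,6-trihydroxy-3-methylphenyl)methyl]phenyl}butan-1-one | CCCC(=O)c1c(O)c(C)c(OC)c(Cc2c(O)cc(O)c(C)c2O)c1O
F2 | step 2 | 1-(2,4,6-trimethoxy-3-methylphenyl)butan-1-one | CCCC(=O)c1c(OC)c(C)c(OC)cc1OC
F3 | step 3 | 3-butanoyl-2,4-dihydroxy-6-methoxy-5-methylbenzaldehyde | CCCC(=O)c1c(O)c(C)c(OC)c(C=O)c1O
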